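**Retrosynthetic overview**
- Target ⇒ bis(3,4-dihydroxyphenyl)methane: the six C–Br bonds are made last by exhaustive electrophilic bromination.
- Bis(3,4-dihydroxyphenyl)methane ⇒ its bis(monocarbonate) by carbonate cleavage.
- Bis(monocarbonate) ⇒ bisphenol F + a dialkyl peroxydicarbonate: the two new aryl C–O bonds are made by ortho C–H oxygenation (key step).
- No ring is formed; both benzene rings and the CH2 bridge are bought in bisphenol F.

Assumption: the target has no stereocentre and is achiral, so the SMILES defines it fully and no stereocontrol or resolution is needed.

**Step 1**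
Reactants: 1 bis(4-hydroxyphenyl)methane (bisphenol F); 2 dihexadecyl peroxydicarbonate
Product: 4 bis[3-(hexadecyloxycarbonyloxy)-4-hydroxyphenyl]methane, via bis(aryl peroxycarbonate) 3 (not isolated)
Conditions: 2 (2.2 equiv), CH2Cl2/HFIP 4:1, 0 → 20 °C, dark, argon, 24 h
Reagents that add atoms: dihexadecyl peroxydicarbonate, CCCCCCCCCCCCCCCCOC(=O)OOC(=O)OCCCCCCCCCCCCCCCC
Why: Proposed new method: the phenol oxygen of 1 attacks the electrophilic O–O bond of 2 (HFIP hydrogen-bonds the carbonyl and polarises the peroxide) and expels hexadecyl hydrogen carbonate, which loses CO2 and makes the O-transfer irreversible; the aryl peroxycarbonate 3 then undergoes a [3,3]-sigmatropic shift that puts the carbonyl oxygen on the ortho carbon, and tautomerisation of the dienone gives the catechol monocarbonate directly at the catechol (not quinone) oxidation level, with the carbonate and the hydrogen-bonded neighbouring OH deactivating the ring against a second oxygenation; the two ortho positions of each ring are equivalent, so one regioisomer forms and no stereocentre is created; the closest known reaction types are the ortho-benzoyloxylation of phenols by dibenzoyl peroxide and Lewis-acid-promoted arene oxygenation with peroxydicarbonates.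

**Step 2**
Reactants: 4 bis[3-(hexadecyloxycarbonyloxy)-4-hydroxyphenyl]methane
Product: 5 bis(3,4-dihydroxyphenyl)methane
Conditions: LiOH·H2O (6 equiv), degassed THF/H2O 3:1, argon, 0 °C → rt, 1 h; then 1 M HCl to pH 2
Reagents that add atoms: none
Why: Saponification of the aryl alkyl carbonate (acyl substitution with aryloxide as leaving group) followed by decarboxylation of the hexadecyl carbonate half-ester frees the catechol, and excluding air until the acid quench keeps the catecholate from oxidising; no stereocentre is involved.

**Step 3**
Reactants: 5 bis(3,4-dihydroxyphenyl)methane; 6 bromine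
Product: 7 bis(2,3,6-tribromo-4,5-dihydroxyphenyl)methane (target)
Conditions: Br2 (6.5 equiv), AcOH, 20 → 50 °C, 6 h; then ice-water, filtration
Reagents that add atoms: bromine, BrBr
Why: Electrophilic aromatic bromination: every open position of 5 (2, 5 and 6 on each ring) is ortho or para to a hydroxyl, so each catechol ring takes up three bromines as simple 4-alkylcatechols do, the acidic AcOH/HBr medium disfavours quinone methide formation at the CH2 bridge, and no stereocentre is created.

**Compound list** (no compound in the route has a stereocentre)
1 | bis(4-hydroxyphenyl)methane (bisphenol F) | Oc1ccc(Cc2ccc(O)cc2)cc1 | starting material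
2 | dihexadecyl peroxydicarbonate | CCCCCCCCCCCCCCCCOC(=O)OOC(=O)OCCCCCCCCCCCCCCCC | starting material
3 | bis[4-(hexadecyloxycarbonylperoxy)phenyl]methane (bis(aryl peroxycarbonate)) | CCCCCCCCCCCCCCCCOC(=O)OOc1ccc(Cc2ccc(OOC(=O)OCCCCCCCCCCCCCCCC)cc2)cc1 | intermediate
4 | bis[3-(hexadecyloxycarbonyloxy)-4-hydroxyphenyl]methane | CCCCCCCCCCCCCCCCOC(=O)Oc1cc(Cc2ccc(O)c(OC(=O)OCCCCCCCCCCCCCCCC)c2)ccc1O | intermediate
5 | bis(3,4-dihydroxyphenyl)methane | Oc1ccc(Cc2ccc(O)c(O)c2)cc1O | intermediate
6 | bromine | BrBr | starting material
7 | bis(2,3,6-tribromo-4,5-dihydroxyphenyl)methane | Oc1c(O)c(Br)c(Cc2c(Br)c(O)c(O)c(Br)c2Br)c(Br)c1Br | target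

**Total step count:** 3
**Longest linear sequence:** 3 steps (1 → 4 → 5 → 7)

**Steps most likely to fail** (highest risk first)

Step 1 (the proposed new C–O bond formation). The polar attack on the O–O bond may be too slow at temperatures where 2 is stable. It may also lose out to acyl transfer onto the phenol oxygen, to one-electron oxidation with phenol coupling, or to a second oxygenation of the same ring. The fallback uses known chemistry, sets out from 1 and comes back to the route at 5, so it replaces steps 1 and 2. Magnesium-mediated ortho-formylation of 1 (MgCl2, Et3N, paraformaldehyde, MeCN, reflux) gives 5,5'-methylenebis(2-hydroxybenzaldehyde) F1. Dakin oxidation of F1 (30% H2O2, NaOH, H2O/THF, 0 °C, argon; then HCl) forms the same two aryl C–O bonds by aryl migration to peroxide oxygen and delivers 5.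

Step 3 (six-fold bromination). Three things can go wrong: ipso attack at the bridge carbon para to a hydroxyl with C–C cleavage, oxidation to o-quinone or quinone methide, and incomplete bromination at the crowded position between OH and CH2. Any quinone can be returned with a bisulfite or dithionite wash, but cleavage cannot be undone. The fallback sets out from 5 and comes back at 7. Exhaustive O-methylation of 5 (Me2SO4, K2CO3, acetone, reflux) gives bis(3,4-dimethoxyphenyl)methane F2, which can form neither quinones nor quinone methides. Forced bromination of F2 (excess Br2, Fe powder cat., CHCl3, reflux) gives bis(2,3,6-tribromo-4,5-dimethoxyphenyl)methane F3. Demethylation of F3 (BBr3, CH2Cl2, −78 °C → rt; then water) gives 7. Bromination of the ether is harder at the hindered positions than on the free catechol, so this fallback trades oxidation risk for forcing conditions.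

Step 2 (carbonate cleavage). The catecholate can oxidise if air gets in before the acid quench, and the waxy 4 may dissolve poorly in aqueous THF. The fallback sets out from 4 and comes back at 5. It replaces solvolysis by hydride reduction (LiAlH4, THF, 0 °C; then 1 M HCl), so the catechol stays bound as an aluminate under reducing, water-free conditions until the quench. This fallback makes no new compound (F0).

**Further compounds**
F1 | step 1 | 5,5'-methylenebis(2-hydroxybenzaldehyde) | O=Cc1cc(Cc2ccc(O)c(C=O)c2)ccc1O
F0 | step 2 | none | none
F2 | step 3 | bis(3,4-dimethoxyphenyl)methane | COc1ccc(Cc2ccc(OC)c(OC)c2)cc1OC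
F3 | step 3 | bis(2,3,6-tribromo-4,5-dimethoxyphenyl)methane | COc1c(OC)c(Br)c(Cc2c(Br)c(OC)c(OC)c(Br)c2Br)c(Br)c1Br
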